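The runs stem from a simulated flask for an exercise; noise was put on by code.

Two questions stand on the autumn flask, which has been followed to 12.0 h and is asked about at 30 h.

| setting | autumn | dawn | flask |
|---|---|---|---|
| substrate | 0.050 M | 0.10 M | 0.050 M |
| reagent | 0.10 M (fed, over 8.0 h) | 0.10 M (fed, over 8.0 h) | 0.100 M (fed, over 8.0 h) |
| remark | the very flask that is asked about, followed so far; the fed solution adds 0.25 times the starting volume | run made earlier; the fed solution adds 0.25 times the starting volume | the fed solution adds 0.25 times the starting volume |
| time |  |  | 30 h |

| run | time / h | intermediate A / % | substrate / % | intermediate B / % | side product / % | target / % | intermediate C / % |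
|---|---|---|---|---|---|---|---|
| autumn | 2.50 | 32.8 | 57.1 | 1.0 | 6.9 | 0 | 0 |
| autumn | 5.00 | 38.6 | 36.1 | 9.6 | 16.3 | 0.9 | 0 |
| autumn | 8.00 | 33.5 | 23.5 | 19.8 | 22.3 | 0 | 0.3 |
| autumn | 10.0 | 30.7 | 18.8 | 24.7 | 24.9 | 0 | 0 |
| autumn | 12.0 | 27.9 | 15.9 | 29.4 | 25.3 | 0 | 0.3 |
| dawn | 2.50 | 29.9 | 54.3 | 1.9 | 14.4 | 0 | 0.6 |
| dawn | 8.00 | 29.0 | 19.5 | 15.0 | 36.5 | 0 | 0 |
| dawn | 15.0 | 21.2 | 9.5 | 22.5 | 44.8 | 0.4 | 1.4 |
| dawn | 20.0 | 20.1 | 8.7 | 21.8 | 48.7 | 1.7 | 0.2 |
| dawn | 30.0 | 16.6 | 6.8 | 20.1 | 53.0 | 1.8 | 1.4 |

(readings scatter by 0.5 percentage points)

1. the species that holds most of what was charged as substrate, at 30 h (substrate / side product / target / intermediate A / intermediate C / intermediate B)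
2. the largest share itself, whichever of these holds it, in percent of the substrate charged

- a species is counted by the substrate in it: one side product counts as two
- charges are per starting volume, the dose included; the dosed solution carries all of it

The bench rule reads the autumn charge, reagent at 2.00 times the substrate, as an excess: the step from intermediate A to intermediate B is then pseudo-first-order, and intermediate A should drain into intermediate B. The dawn run marks the border of that rule. This reckoning assumes one reagent held in intermediate B and two in intermediate C and in target, and on that count dawn keeps 73.5% of its reagent free at 30.0 h, yet its intermediate B goes from 22.5% to 20.1% after 15.0 h. So the step is read as running both ways, with the split between intermediate A and intermediate B taken to follow the free reagent concentration: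

free reagent, dawn = 0.0588 M

hold quotient = (20.1% / 16.6%) / free reagent = 20.6 M⁻¹

This hold quotient, intermediate B over intermediate A per unit of free reagent, is a reading from dawn and carries its scatter. For autumn at 30 h, with reagent held as at 12.0 h:

free reagent = 0.0682 M, so intermediate B over intermediate A = 1.41

With substrate over intermediate A as in dawn, 0.410, and with intermediate C and target left out of this reckoning, intermediate B takes 49.9% of what is not side product, and the two would tie at 33.3%. Reaching that tie asks for 0.592 of the side product's recent pace. Taking that pace to follow substrate times intermediate A, which falls to 0.519 of its value, the mean pace is 0.759, higher than the tie asks. This reckoning therefore commits to side product at 35.5%, ahead of intermediate B at 32.2%.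

The forecast named intermediate B at 46%, within 40% to 53%, noting that “Dawn had only 1 equivalent of reagent and stalled”.

The autumn flask gives side product at 36.0%, above intermediate B at 28.1% and intermediate A at 22.2%.

    substrate ⇌ intermediate A (K = 2.26, k = 0.237 h⁻¹)
    reagent + intermediate A ⇌ intermediate B (K = 19.0 M⁻¹, k = 2.53 M⁻¹ h⁻¹)
    reagent + intermediate B ⇌ intermediate C (K = 8.22 M⁻¹, k = 0.0994 M⁻¹ h⁻¹)
    intermediate C ⇌ target (K = 3.10, k = 0.234 h⁻¹)
    substrate + intermediate A → side product (k = 2.29 M⁻¹ h⁻¹)

With 82% of its reagent left, the hold quotient gives a ratio of 1.35 for intermediate B over intermediate A, and the flask holds 1.27. The neighbour charged with 0.030 M of substrate keeps 87% of its reagent, so the quotient gives 1.43, and that neighbour holds 1.32, with intermediate B at 33.5%.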